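**Retrosynthetic overview**
1. The target (11) is a (2S)-flavanone whose 2-aryl group is a 2-(4-methoxyphenyl)benzofuran bound through C5. C2 of the chromanone is the only stereocentre and is set last, by enantioselective 1,4-reduction of flavone 9.
2. The pyranone ring of 9 is opened to 1,3-diketone 8, which comes from a Claisen condensation of paeonol (6) with benzofuran methyl ester 5.
3. The strategy rests on the furan ring of the benzofuran. Its C2 and C3 both trace back to carbonyl carbons: C2 to the acyl carbon of a 4-methoxybenzoate carried on O1, and C3 to a formyl carbon ortho to that oxygen. The C2=C3 bond of 5 is therefore cut back to aryl ester–aldehyde 3 and made by reductive coupling with low-valent titanium.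
4. Compound 3 is one O-acylation away from methyl 3-formyl-4-hydroxybenzoate (1) and 4-methoxybenzoyl chloride (2).
5. Ring order: furan ring of the benzofuran (step 2), then the pyranone ring (step 4), then the stereocentre (step 5).

Key step: step 2

Assumption: the sense of induction in step 5 is inferred by analogy with 3-substituted cyclohexenones (hydride delivered to the same enone face), which points to the (S)-ligand for the 2S product; the configuration is to be confirmed by circular dichroism, and the (R)-ligand is used in the same step if the analogy fails.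

**Step 1**
Reactants: 1 methyl 3-formyl-4-hydroxybenzoate; 2 4-methoxybenzoyl chloride
Product: 3 methyl 3-formyl-4-[(4-methoxybenzoyl)oxy]benzoate
Conditions: Et3N, DMAP (cat.), CH2Cl2, 0 °C to rt
Reagents that add atoms: none
Why: DMAP-catalysed O-acylation (nucleophilic acyl substitution) of the acidic phenol by the acid chloride; the aldehyde and the methyl ester are inert under these conditions.

**Step 2**
Reactants: 3 methyl 3-formyl-4-[(4-methoxybenzoyl)oxy]benzoate
Product: 5 methyl 2-(4-methoxyphenyl)-1-benzofuran-5-carboxylate, via cyclic titanium diolate 4 (not isolated)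
Conditions: TiCl3 (4 equiv), Zn dust (8 equiv), THF, reflux, 2 h; then 3 in THF added by syringe pump over 8 h at high dilution, reflux
Reagents that add atoms: none
Why: Low-valent titanium made from TiCl3 and Zn transfers an electron to the formyl group, the more easily reduced carbonyl, and the titanium-bound ketyl carbon (future C3) attacks the neighbouring ester carbonyl carbon (future C2) to give cyclic titanium diolate 4, which is deoxygenated on titanium to the C2=C3 double bond. The closest known reaction is the McMurry-type oxo-ester coupling of ortho-acyloxyaryl carbonyl compounds to benzofurans (and of the corresponding oxo-amides to indoles). The furan ring closes in a 5-exo-trig mode, the ketyl carbon adding to an ester C=O whose oxygen stays outside the new ring. No stereocentre remains, because both carbinol carbons of 4 become sp2 and aromatisation of the furan drives the deoxygenation. The step needs intramolecular ketyl–ester coupling to win over aldehyde–aldehyde pinacol or stilbene formation, which the ortho placement of the ester (five-membered transition state) and slow addition at high dilution should secure; the remote methyl ester has no ketyl beside it and is not reduced by this reagent, and the aryl methyl ether is inert.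

**Step 3**
Reactants: 5 methyl 2-(4-methoxyphenyl)-1-benzofuran-5-carboxylate; 6 paeonol
Product: 8 1-(2-hydroxy-4-methoxyphenyl)-3-[2-(4-methoxyphenyl)-1-benzofuran-5-yl]propane-1,3-dione, via paeonol disodium dianion 7 (not isolated)
Conditions: 6, NaH (4 equiv), THF, 0 °C to rt; then 5, reflux; then 1 M aq. HCl, 0 °C
Reagents that add atoms: none
Why: Crossed Claisen condensation in which the enolate carbon of dianion 7 attacks the non-enolisable methyl ester of 5, and deprotonation of the 1,3-diketone formed by the excess base drives the equilibrium; the benzofuran and the aryl ethers are inert to NaH.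

**Step 4**
Reactants: 8 1-(2-hydroxy-4-methoxyphenyl)-3-[2-(4-methoxyphenyl)-1-benzofuran-5-yl]propane-1,3-dione
Product: 9 7-methoxy-2-[2-(4-methoxyphenyl)-1-benzofuran-5-yl]-4H-chromen-4-one
Conditions: conc. H2SO4 (cat.), AcOH, 100 °C
Reagents that add atoms: none
Why: Acid-catalysed cyclodehydration, the closing step of the classical diketone route to flavones, in which the phenol adds to the distal enolised carbonyl and loss of water gives the conjugated 4-pyranone; aryl methyl ethers and the 2-arylbenzofuran should tolerate catalytic acid in AcOH.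

**Step 5**
Reactants: 9 7-methoxy-2-[2-(4-methoxyphenyl)-1-benzofuran-5-yl]-4H-chromen-4-one
Product: 11 (2S)-7-methoxy-2-[2-(4-methoxyphenyl)-1-benzofuran-5-yl]-2,3-dihydro-4H-chromen-4-one, via silyl enol ether 10 (not isolated)
Conditions: Cu(OAc)2·H2O (5 mol%), (S)-DTBM-SEGPHOS (5.5 mol%), (EtO)2MeSiH (3 equiv), toluene/THF, 0 °C to rt; then 1 M aq. HCl, THF, 0 °C
Reagents that add atoms: none
Why: Copper hydride-catalysed asymmetric conjugate reduction of a β,β-disubstituted cyclic enone (here a 2-substituted chromone), in which the bisphosphine-bound copper hydride delivers hydride to one face of C2 and so sets the 2S centre under ligand control; the copper enolate is trapped by the silane as silyl enol ether 10, which can neither be reduced further nor open the pyranone ring by β-elimination, and cold dilute acid then protonates C3 without epimerising C2.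

**Compound list**
1 | methyl 3-formyl-4-hydroxybenzoate | COC(=O)c1ccc(O)c(C=O)c1 | starting material
2 | 4-methoxybenzoyl chloride | COc1ccc(C(Cl)=O)cc1 | starting material
3 | methyl 3-formyl-4-[(4-methoxybenzoyl)oxy]benzoate | COC(=O)c1ccc(OC(=O)c2ccc(OC)cc2)c(C=O)c1 | intermediate
4 | cyclic dichlorotitanium 2,3-diolate of methyl 2,3-dihydroxy-2-(4-methoxyphenyl)-2,3-dihydro-1-benzofuran-5-carboxylate (monomeric drawing of the titanium-bound pinacolate, racemic, not isolated) | COC(=O)c1ccc2c(c1)C1O[Ti](Cl)(Cl)OC1(c1ccc(OC)cc1)O2 | intermediate
5 | methyl 2-(4-methoxyphenyl)-1-benzofuran-5-carboxylate | COC(=O)c1ccc2oc(-c3ccc(OC)cc3)cc2c1 | intermediate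
6 | paeonol, 1-(2-hydroxy-4-methoxyphenyl)ethan-1-one | CC(=O)c1ccc(OC)cc1O | starting material
7 | paeonol disodium dianion (sodium phenoxide and sodium enolate, not isolated) | [Na+].[Na+].C=C([O-])c1ccc(OC)cc1[O-] | intermediate
8 | 1-(2-hydroxy-4-methoxyphenyl)-3-[2-(4-methoxyphenyl)-1-benzofuran-5-yl]propane-1,3-dione (drawn as the diketo form) | COc1ccc(-c2cc3cc(C(=O)CC(=O)c4ccc(OC)cc4O)ccc3o2)cc1 | intermediate
9 | 7-methoxy-2-[2-(4-methoxyphenyl)-1-benzofuran-5-yl]-4H-chromen-4-one | COc1ccc(-c2cc3cc(-c4cc(=O)c5ccc(OC)cc5o4)ccc3o2)cc1 | intermediate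
10 | (2S)-4-{[diethoxy(methyl)silyl]oxy}-7-methoxy-2-[2-(4-methoxyphenyl)-1-benzofuran-5-yl]-2H-chromene (not isolated) | COc1ccc(-c2cc3cc([C@@H]4C=C(O[Si](C)(OCC)OCC)c5ccc(OC)cc5O4)ccc3o2)cc1 | intermediate
11 | (2S)-7-methoxy-2-[2-(4-methoxyphenyl)-1-benzofuran-5-yl]-2,3-dihydro-4H-chromen-4-one | COc1ccc(-c2cc3cc([C@@H]4CC(=O)c5ccc(OC)cc5O4)ccc3o2)cc1 | target

**Step count**
Total steps: 5. Longest linear sequence: 5 steps (1 → 3 → 5 → 8 → 9 → 11).

**Steps most likely to fail**

Step 2 (reductive ester–aldehyde coupling). The ketyl may couple with a second aldehyde molecule instead of the ortho ester, the formyl group may simply be reduced, or the activated aryl ester may be cleaved by the Lewis-acidic titanium salts before coupling. The fallback sets out from 1 and returns at 5. Compound 1 would be reduced with NaBH4 in MeOH at 0 °C to methyl 4-hydroxy-3-(hydroxymethyl)benzoate F1. Treatment with PPh3·HBr in refluxing MeCN should give [2-hydroxy-5-(methoxycarbonyl)benzyl]triphenylphosphonium bromide F2. Heating F2 with acid chloride 2 and Et3N in toluene would acylate the phenol and let the ylide olefinate the new ester carbonyl (intramolecular Wittig reaction), closing the same C2=C3 bond to give 5.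

Step 5 (asymmetric conjugate reduction). The electron-rich 2-aryl chromone may react sluggishly with the copper hydride, 1,2-reduction of the carbonyl may compete, and the enantiomeric purity may erode if the copper enolate expels the ring phenoxide (opening to the chalcone) before it is silylated. The fallback sets out from 5 and returns at 11. Ester 5 would be reduced with i-Bu2AlH (CH2Cl2, −78 °C) to [2-(4-methoxyphenyl)-1-benzofuran-5-yl]methanol F3 and oxidised with MnO2 to 2-(4-methoxyphenyl)-1-benzofuran-5-carbaldehyde F4. Claisen–Schmidt condensation with paeonol 6 (KOH, EtOH) should give (E)-1-(2-hydroxy-4-methoxyphenyl)-3-[2-(4-methoxyphenyl)-1-benzofuran-5-yl]prop-2-en-1-one F5. NaOAc in refluxing EtOH would close it by oxa-Michael addition to the racemic flavanone F6. Kinetic resolution by transfer hydrogenation with Cp*RhCl[(R,R)-TsDPEN] and HCO2H/Et3N is expected to reduce the 2R antipode faster to the cis-(2R,4R)-flavan-4-ol F7 and leave the 2S ketone, which is 11 (at most half of the material).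

Step 3 (Claisen condensation). C-acylation may be slow or incomplete, because the aryl methyl ester is a weak acylating agent for the poorly soluble dianion, and retro-Claisen cleavage may set in on prolonged heating. The fallback sets out from 5 and returns at 8. Ester 5 would be saponified (LiOH, THF/MeOH/H2O; then HCl) to 2-(4-methoxyphenyl)-1-benzofuran-5-carboxylic acid F8. Coupling with paeonol 6 (EDC·HCl, DMAP, CH2Cl2) should give 2-acetyl-5-methoxyphenyl 2-(4-methoxyphenyl)-1-benzofuran-5-carboxylate F9. KOt-Bu in THF would then move the acyl group from oxygen to the enolate carbon (Baker–Venkataraman rearrangement) to give 8.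

**Further compounds**
F1 | step 2 | methyl 4-hydroxy-3-(hydroxymethyl)benzoate | COC(=O)c1ccc(O)c(CO)c1
F2 | step 2 | [2-hydroxy-5-(methoxycarbonyl)benzyl]triphenylphosphonium bromide | COC(=O)c1ccc(O)c(C[P+](c2ccccc2)(c2ccccc2)c2ccccc2)c1.[Br-]
F3 | step 5 | [2-(4-methoxyphenyl)-1-benzofuran-5-yl]methanol | COc1ccc(-c2cc3cc(CO)ccc3o2)cc1
F4 | step 5 | 2-(4-methoxyphenyl)-1-benzofuran-5-carbaldehyde | COc1ccc(-c2cc3cc(C=O)ccc3o2)cc1
F5 | step 5 | (E)-1-(2-hydroxy-4-methoxyphenyl)-3-[2-(4-methoxyphenyl)-1-benzofuran-5-yl]prop-2-en-1-one | COc1ccc(-c2cc3cc(/C=C/C(=O)c4ccc(OC)cc4O)ccc3o2)cc1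
F6 | step 5 | racemic 7-methoxy-2-[2-(4-methoxyphenyl)-1-benzofuran-5-yl]-2,3-dihydro-4H-chromen-4-one | COc1ccc(-c2cc3cc(C4CC(=O)c5ccc(OC)cc5O4)ccc3o2)cc1
F7 | step 5 | (2R,4R)-7-methoxy-2-[2-(4-methoxyphenyl)-1-benzofuran-5-yl]-3,4-dihydro-2H-chromen-4-ol | COc1ccc(-c2cc3cc([C@H]4C[C@@H](O)c5ccc(OC)cc5O4)ccc3o2)cc1
F8 | step 3 | 2-(4-methoxyphenyl)-1-benzofuran-5-carboxylic acid | COc1ccc(-c2cc3cc(C(=O)O)ccc3o2)cc1
F9 | step 3 | 2-acetyl-5-methoxyphenyl 2-(4-methoxyphenyl)-1-benzofuran-5-carboxylate | COc1ccc(-c2cc3cc(C(=O)Oc4cc(OC)ccc4C(C)=O)ccc3o2)cc1
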